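(The readings come from a simulation for substances that don't exist.)

The ratio 50.0 % of reagent charged to substrate charged in Wednesday's flask is the number to carry. Call it the roof: the most target, in percent of the substrate charged, if each target takes one reagent. That makes reagent the limiting reagent here.

the same everywhere: substrate 10 mM
- Wednesday's: reagent 5 mM; temperature 50 °C; the very flask that is asked about, followed so far
- Friday's: reagent 10 mM; temperature 35 °C; run made earlier
- flask: reagent 5.00 mM; temperature 50 °C; time 30 min

- Wednesday's (time / min: target / %): 3.00: 47; 6.00: 49; 10.0: 47; 12.0: 50; 15.0: 53; 20.0: 49
- Friday's (time / min: target / %): 0.667: 24; 1.33: 43; 2.00: 55; 3.00: 62; 4.00: 73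

(standard deviation of a reading: 2 percentage points)

- ash: change nothing and wait 30 min more
- cedar: at 30 min add substrate, 50.0 % of the amount charged, then wait 30 min
- maple: at 30 min add reagent, 100 % of the amount charged, then wait 30 min
- oak: at 30 min raise the temperature by 20 K, then wait 30 min

- what is added takes up no volume worth counting
- a reading or a percentage of target counts all its forms, free or not

1. target, in percent of the substrate first charged, at 30 min
2. the option that brings most further target ("none" if no option brings more than 2 percentage points) (ash / cedar / maple / oak / none)
3. target present, in percent of the substrate first charged, after ash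
4. target present, in percent of the substrate first charged, after cedar

Now run Wednesday's flask in slow motion, as my own reckoning.

In the first instants both charges are present and the reaction is quick. Friday's flask, colder but with twice the reagent, reads 55 % at 2.00 min. Wednesday's first reading, at 3.00 min, already stands at 94.0 % of the roof.

In the middle, the six readings average

    49.2 %, against a roof of 50.0 %,

which is level with the roof at a scatter of 2 percentage points per reading. Is this a limit of the target itself? No: Friday's flask has a roof of 100 %, and its last reading of 73 % climbs past Wednesday's plateau.

So freeze the end of Wednesday's flask at the roof: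

    [target] at 30 min = 50.0 % × 10 mM = 5.00 mM

Ash, cedar and oak add no reagent, so I expect the roof, in percent of the substrate first charged, to stay. Maple lifts it:

    new roof = 5.00 mM × (1 + 100 %) / 10 mM = 100 %

That is a gain of 50 points. I commit to 50.0 % now and to maple.

The forecast gives 49.5 % (47.5 % to 51 %), a shade below my figure, and maple as best, with 49.5 % after ash and 49.7 % after cedar. Its ground: “the reagent is used up, and the target looks stable”.

The flask gives 50.0 %, crystals counted in, 50.0 % after ash and 50.0 % after cedar, and maple brings 50 points.

    substrate + reagent → target, rate k1*[substrate]^0.5*[reagent] (k = 0.220 L⁰·⁵ mol⁻⁰·⁵ s⁻¹, Ea = 55.0 kJ mol⁻¹)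
    crystals ⇌ target, rate k2*(cs2 - [target]) while solid is left; crystals form when [target] > cs2 (solubility = 3.60 mM, k = 3.80 s⁻¹)
    (constants at 50 °C)

Wednesday's flask stops at the roof because reagent runs short, with 0 % of it left at 30.0 min: relieved of that shortage, the flask gives 100 % instead of 50.0 %. A reagent charge of 5.50 mM moves the answer at 30 min by 5 points, past the forecast's high end of 51 %. The neighbour with 25 mM of substrate has a roof of 20.0 % and gives 20.0 %.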